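The route rests on tracing the dimethylpyran ring fused to ring B (O, CMe2, CH=CH and the aromatic carbons C-4′/C-5′) back to a five-membered 2,2-dimethyl-3-methylene-2,3-dihydrobenzofuran, available in one step by allene heteroannulation. In the key step [hydroxy(tosyloxy)iodo]benzene drives the exocyclic CH2 into the ring. Aromatic C-5′ is para to the 2′-oxygen and next to the oxygen-bearing C-4′, so it is an excellent migrating group. It shifts from C-3 to that CH2 and delivers the six-membered chroman-3-one. A Bamford–Stevens reaction then sets the C3=C4 alkene. Suzuki coupling with a 3-iodochromone builds the isoflavone. The 6-prenyl group follows regiospecifically from a 5-O-allyl Claisen rearrangement and cross-metathesis.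

Key step: step 4

Remark: the target has no stereocentre and no open-chain stereogenic double bond, so it is one achiral compound and needs no enantiocontrol. The transient stereocentres in 6 and 19 are racemic and are erased.

Step 1
Reactants: 1 4-bromoresorcinol
Product: 2 4-bromo-6-iodobenzene-1,3-diol
Conditions: NIS (1.0 equiv), MeCN, 0 °C
Reagents that add atoms: N-iodosuccinimide, O=C1CCC(=O)N1I
Why: Electrophilic aromatic iodination: C-6 is ortho to one hydroxyl and para to the other and is less crowded than C-2 between the two hydroxyls, so mono-iodination should occur there and gives an iodide that can be addressed in the presence of the bromide.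

Step 2
Reactants: 2 4-bromo-6-iodobenzene-1,3-diol; 3 3-methylbuta-1,2-diene
Product: 4 5-bromo-2,2-dimethyl-3-methylidene-2,3-dihydro-1-benzofuran-6-ol
Conditions: Pd(OAc)2 (5 mol %), PPh3 (10 mol %), K2CO3, n-Bu4NCl, DMF, 80 °C, sealed tube
Reagents that add atoms: none
Why: Larock-type palladium-catalysed heteroannulation of a 1,2-diene: oxidative addition takes C–I before C–Br, the aryl group adds to the central allene carbon, and the neighbouring phenoxide attacks the more substituted terminus of the π-allylpalladium, which places CMe2 next to oxygen and leaves the exocyclic methylene.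

Step 3
Reactants: 4 5-bromo-2,2-dimethyl-3-methylidene-2,3-dihydro-1-benzofuran-6-ol
Product: 5 5-bromo-6-(methoxymethoxy)-2,2-dimethyl-3-methylidene-2,3-dihydro-1-benzofuran
Conditions: MOMCl, i-Pr2NEt, CH2Cl2, 0 °C to rt
Reagents that add atoms: chloromethyl methyl ether, COCCl
Why: O-Alkylation of the phenoxide (MOM protection) masks the phenol, which iodine(III) would otherwise oxidise in step 4, and the base-only conditions leave the acid-sensitive styrene untouched.

Step 4
Reactants: 5 5-bromo-6-(methoxymethoxy)-2,2-dimethyl-3-methylidene-2,3-dihydro-1-benzofuran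
Product: 8 6-bromo-7-(methoxymethoxy)-2,2-dimethylchroman-3-one, via {[5-bromo-3-methoxy-6-(methoxymethoxy)-2,2-dimethyl-2,3-dihydro-1-benzofuran-3-yl]methyl}(phenyl)iodonium tosylate 6 (not isolated), via 6-bromo-3,3-dimethoxy-7-(methoxymethoxy)-2,2-dimethylchromane 7 (not isolated)
Conditions: PhI(OH)OTs (1.1 equiv), MeOH–H2O 95:5, 0 °C, short contact time; aq NaHCO3 quench
Reagents that add atoms: water, O (carbonyl oxygen of 8); methanol, CO (methoxy groups of 6 and 7 only); [hydroxy(tosyloxy)iodo]benzene, OI(c1ccccc1)OS(=O)(=O)c1ccc(C)cc1 (phenyliodonio group and tosylate of 6 only)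
Why: The iodine(III) electrophile adds to the terminal CH2 of the electron-rich exocyclic styrene, methanol caps the tertiary benzylic cation at C-3 to give 6, and loss of iodobenzene from the primary carbon is assisted by aromatic C-3a, which bridges and shifts from C-3 to CH2 while the methoxy group stabilises the charge left at C-3; ketal 7 and then ketone 8 follow by solvolysis. This is the known iodine(III)-mediated oxidative rearrangement of 1,1-disubstituted aryl alkenes, used as a ring expansion of exocyclic methylene benzo-fused rings (1-methyleneindane to 2-tetralone, 1-methylenetetralin to 2-benzosuberone). No ring is closed by cyclisation: the five-membered O1–C2–C3–C3a–C7a ring grows to the six-membered O1–C2–C3–C4–C4a–C8a ring by a 1,2-aryl shift through a three-membered phenonium-like bridge. No stereocentre remains in 8, and C-3 of 6 is racemic and is erased. The step needs alkene over arene chemoselectivity and aryl over alkyl migration: the 1,1-disubstituted alkene conjugated with two oxygen donors is the most nucleophilic site, and C-3a is para to OMOM and ortho to the carbon bearing O1, which makes it the better migrating group. Should C-2 migrate instead, the chroman-4-one formed would give the same chromene in step 5.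

Step 5
Reactants: 8 6-bromo-7-(methoxymethoxy)-2,2-dimethylchroman-3-one
Product: 11 6-bromo-7-(methoxymethoxy)-2,2-dimethyl-2H-chromene, via N′-[6-bromo-7-(methoxymethoxy)-2,2-dimethylchroman-3-ylidene]-4-methylbenzenesulfonohydrazide 9 (not isolated), via 6-bromo-3-diazo-7-(methoxymethoxy)-2,2-dimethylchromane 10 (not isolated)
Conditions: TsNHNH2, 1,4-dioxane, 70 °C; then LiOt-Bu, 110 °C
Reagents that add atoms: p-toluenesulfonohydrazide, Cc1ccc(cc1)S(=O)(=O)NN (atoms remain only in 9 and 10)
Why: One-pot aprotic Bamford–Stevens reaction: base-induced loss of sulfinate from 9 gives diazoalkane 10, whose carbene undergoes a 1,2-hydride shift, and because C-2 is quaternary only the benzylic C-4 hydrogens can migrate, so C3=C4 is the only alkene possible.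

Step 6
Reactants: 12 2′,4′,6′-trihydroxyacetophenone
Product: 13 1-[2,6-dihydroxy-4-(methoxymethoxy)phenyl]ethan-1-one
Conditions: MOMCl (1.0 equiv), i-Pr2NEt, THF, 0 °C
Reagents that add atoms: chloromethyl methyl ether, COCCl
Why: Selective O-alkylation: the 4-hydroxyl is the only one not tied up in a hydrogen bond to the acetyl carbonyl and is the most acidic, so one equivalent of MOMCl should react there.

Step 7
Reactants: 13 1-[2,6-dihydroxy-4-(methoxymethoxy)phenyl]ethan-1-one
Product: 14 1-[2-(allyloxy)-6-hydroxy-4-(methoxymethoxy)phenyl]ethan-1-one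
Conditions: allyl bromide (1.1 equiv), K2CO3, acetone, reflux
Reagents that add atoms: allyl bromide, C=CCBr
Why: Williamson etherification: the two ortho hydroxyls are equivalent, and after the first allylation the remaining one is locked in a strong hydrogen bond to the carbonyl, which stops the reaction at the mono-ether.

Step 8
Reactants: 14 1-[2-(allyloxy)-6-hydroxy-4-(methoxymethoxy)phenyl]ethan-1-one
Product: 16 5-(allyloxy)-3-iodo-7-(methoxymethoxy)-4H-chromen-4-one, via (E)-1-[2-(allyloxy)-6-hydroxy-4-(methoxymethoxy)phenyl]-3-(dimethylamino)prop-2-en-1-one 15 (not isolated)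
Conditions: DMF-DMA, toluene, 90 °C; evaporate; I2, CHCl3, rt
Reagents that add atoms: N,N-dimethylformamide dimethyl acetal, COC(OC)N(C)C; iodine, II
Why: Condensation of the methyl ketone with DMF-DMA gives the enaminone, and iodine then iodinates its α-carbon and triggers addition–elimination by the free ortho hydroxyl (iodocyclisation of 2-hydroxyaryl enaminones to 3-iodochromones), which fixes the allyloxy group at C-5.

Step 9
Reactants: 11 6-bromo-7-(methoxymethoxy)-2,2-dimethyl-2H-chromene; 16 5-(allyloxy)-3-iodo-7-(methoxymethoxy)-4H-chromen-4-one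
Product: 18 5-(allyloxy)-7-(methoxymethoxy)-3-[7-(methoxymethoxy)-2,2-dimethyl-2H-chromen-6-yl]-4H-chromen-4-one, via 2-[7-(methoxymethoxy)-2,2-dimethyl-2H-chromen-6-yl]-4,4,5,5-tetramethyl-1,3,2-dioxaborolane 17 (not isolated)
Conditions: 11, B2pin2, KOAc, Pd(dppf)Cl2 (5 mol %), 1,4-dioxane, 90 °C; then 16, aq K2CO3, 60 °C
Reagents that add atoms: bis(pinacolato)diboron, CC1(C)OB(OC1(C)C)B1OC(C)(C)C(C)(C)O1 (boryl group of 17 only)
Why: One-pot Miyaura borylation/Suzuki–Miyaura coupling: the electron-poor C3–I bond of the iodochromone adds to palladium(0) rapidly at moderate temperature, which should spare the allyl aryl ether and the base-sensitive pyranone.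

Step 10
Reactants: 18 5-(allyloxy)-7-(methoxymethoxy)-3-[7-(methoxymethoxy)-2,2-dimethyl-2H-chromen-6-yl]-4H-chromen-4-one
Product: 20 6-allyl-5-hydroxy-7-(methoxymethoxy)-3-[7-(methoxymethoxy)-2,2-dimethyl-2H-chromen-6-yl]-4H-chromen-4-one, via 6-allyl-7-(methoxymethoxy)-3-[7-(methoxymethoxy)-2,2-dimethyl-2H-chromen-6-yl]-4H-chromene-4,5(6H)-dione 19 (not isolated)
Conditions: PhNEt2, 200 °C, sealed tube
Reagents that add atoms: none
Why: Aromatic Claisen rearrangement ([3,3]-sigmatropic shift, then tautomerisation of dienone 19): of the two positions ortho to O-5 one is the ring-fusion carbon C-4a, so the allyl group can only arrive at C-6, and the freed 5-OH is stabilised by its hydrogen bond to C-4=O.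

Step 11
Reactants: 20 6-allyl-5-hydroxy-7-(methoxymethoxy)-3-[7-(methoxymethoxy)-2,2-dimethyl-2H-chromen-6-yl]-4H-chromen-4-one
Product: 21 5-hydroxy-7-(methoxymethoxy)-3-[7-(methoxymethoxy)-2,2-dimethyl-2H-chromen-6-yl]-6-(3-methylbut-2-en-1-yl)-4H-chromen-4-one
Conditions: Grubbs second-generation catalyst (5 mol %), 2-methylbut-2-ene/CH2Cl2, 40 °C, sealed tube
Reagents that add atoms: 2-methylbut-2-ene, CC=C(C)C
Why: Olefin cross-metathesis: the terminal allyl alkene is the only unhindered alkene, whereas the cis-disubstituted chromene alkene next to the quaternary CMe2 and the trisubstituted product alkene are poor substrates, so exchange with excess 2-methylbut-2-ene should stop at the prenyl group.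

Step 12
Reactants: 21 5-hydroxy-7-(methoxymethoxy)-3-[7-(methoxymethoxy)-2,2-dimethyl-2H-chromen-6-yl]-6-(3-methylbut-2-en-1-yl)-4H-chromen-4-one
Product: 22 krausianone 2
Conditions: p-TsOH·H2O (20 mol %), MeOH–CH2Cl2, 40 °C
Reagents that add atoms: none
Why: Acid-catalysed acetal exchange with methanol removes both MOM groups under conditions mild enough to avoid addition of the 5- or 7-hydroxyl to the prenyl alkene and to leave the chromene intact.

Compound list
1 | 4-bromoresorcinol (4-bromobenzene-1,3-diol) | Oc1ccc(Br)c(O)c1 | starting material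
2 | 4-bromo-6-iodobenzene-1,3-diol | Oc1cc(O)c(Br)cc1I | intermediate
3 | 3-methylbuta-1,2-diene | CC(C)=C=C | starting material
4 | 5-bromo-2,2-dimethyl-3-methylidene-2,3-dihydro-1-benzofuran-6-ol | C=C1c2cc(Br)c(O)cc2OC1(C)C | intermediate
5 | 5-bromo-6-(methoxymethoxy)-2,2-dimethyl-3-methylidene-2,3-dihydro-1-benzofuran | C=C1c2cc(Br)c(OCOC)cc2OC1(C)C | intermediate
6 | {[5-bromo-3-methoxy-6-(methoxymethoxy)-2,2-dimethyl-2,3-dihydro-1-benzofuran-3-yl]methyl}(phenyl)iodonium tosylate (racemic) | COCOc1cc2OC(C)(C)C(OC)(C[I+]c3ccccc3)c2cc1Br.[O-]S(=O)(=O)c1ccc(C)cc1 | intermediate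
7 | 6-bromo-3,3-dimethoxy-7-(methoxymethoxy)-2,2-dimethylchromane | COCOc1cc2OC(C)(C)C(OC)(OC)Cc2cc1Br | intermediate
8 | 6-bromo-7-(methoxymethoxy)-2,2-dimethylchroman-3-one | COCOc1cc2OC(C)(C)C(=O)Cc2cc1Br | intermediate
9 | N′-[6-bromo-7-(methoxymethoxy)-2,2-dimethylchroman-3-ylidene]-4-methylbenzenesulfonohydrazide | COCOc1cc2OC(C)(C)C(=NNS(=O)(=O)c3ccc(C)cc3)Cc2cc1Br | intermediate
10 | 6-bromo-3-diazo-7-(methoxymethoxy)-2,2-dimethylchromane | COCOc1cc2OC(C)(C)C(=[N+]=[N-])Cc2cc1Br | intermediate
11 | 6-bromo-7-(methoxymethoxy)-2,2-dimethyl-2H-chromene | COCOc1cc2OC(C)(C)C=Cc2cc1Br | intermediate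
12 | 2′,4′,6′-trihydroxyacetophenone | CC(=O)c1c(O)cc(O)cc1O | starting material
13 | 1-[2,6-dihydroxy-4-(methoxymethoxy)phenyl]ethan-1-one | CC(=O)c1c(O)cc(OCOC)cc1O | intermediate
14 | 1-[2-(allyloxy)-6-hydroxy-4-(methoxymethoxy)phenyl]ethan-1-one | CC(=O)c1c(O)cc(OCOC)cc1OCC=C | intermediate
15 | (E)-1-[2-(allyloxy)-6-hydroxy-4-(methoxymethoxy)phenyl]-3-(dimethylamino)prop-2-en-1-one | CN(C)/C=C/C(=O)c1c(O)cc(OCOC)cc1OCC=C | intermediate
16 | 5-(allyloxy)-3-iodo-7-(methoxymethoxy)-4H-chromen-4-one | C=CCOc1cc(OCOC)cc2occ(I)c(=O)c12 | intermediate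
17 | 2-[7-(methoxymethoxy)-2,2-dimethyl-2H-chromen-6-yl]-4,4,5,5-tetramethyl-1,3,2-dioxaborolane | COCOc1cc2OC(C)(C)C=Cc2cc1B1OC(C)(C)C(C)(C)O1 | intermediate
18 | 5-(allyloxy)-7-(methoxymethoxy)-3-[7-(methoxymethoxy)-2,2-dimethyl-2H-chromen-6-yl]-4H-chromen-4-one | C=CCOc1cc(OCOC)cc2occ(-c3cc4C=CC(C)(C)Oc4cc3OCOC)c(=O)c12 | intermediate
19 | 6-allyl-7-(methoxymethoxy)-3-[7-(methoxymethoxy)-2,2-dimethyl-2H-chromen-6-yl]-4H-chromene-4,5(6H)-dione (racemic ortho-dienone) | C=CCC1C(OCOC)=CC2=C(C1=O)C(=O)C(-c1cc3C=CC(C)(C)Oc3cc1OCOC)=CO2 | intermediate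
20 | 6-allyl-5-hydroxy-7-(methoxymethoxy)-3-[7-(methoxymethoxy)-2,2-dimethyl-2H-chromen-6-yl]-4H-chromen-4-one | C=CCc1c(OCOC)cc2occ(-c3cc4C=CC(C)(C)Oc4cc3OCOC)c(=O)c2c1O | intermediate
21 | 5-hydroxy-7-(methoxymethoxy)-3-[7-(methoxymethoxy)-2,2-dimethyl-2H-chromen-6-yl]-6-(3-methylbut-2-en-1-yl)-4H-chromen-4-one | CC(C)=CCc1c(OCOC)cc2occ(-c3cc4C=CC(C)(C)Oc4cc3OCOC)c(=O)c2c1O | intermediate
22 | krausianone 2, 5,7-dihydroxy-3-(7-hydroxy-2,2-dimethyl-2H-chromen-6-yl)-6-(3-methylbut-2-en-1-yl)-4H-chromen-4-one | CC(C)=CCc1c(O)cc2occ(-c3cc4c(cc3O)OC(C)(C)C=C4)c(=O)c2c1O | target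

Total step count: 12. Longest linear sequence: 9 steps (steps 1–5 and 9–12).

Steps most likely to fail

Step 4. The sulfonic acid released during the reaction may strip the MOM group, after which iodine(III) would oxidise the free phenol. Solvent capture without migration (vicinal dimethoxylation) or attack of iodine(III) on the electron-rich arene may also compete. The fallback keeps the 1,2-aryl shift but replaces the hypervalent iodine leaving group with a halohydrin semipinacol rearrangement. It sets out from 5. NBS in aqueous THF at 0 °C should give the bromohydrin 5-bromo-3-(bromomethyl)-6-(methoxymethoxy)-2,2-dimethyl-2,3-dihydro-1-benzofuran-3-ol F1. Silver triflate with 2,6-di-tert-butyl-4-methylpyridine in CH2Cl2 should then abstract the primary bromide with aryl participation, and the hydroxyl group takes up the charge at C-3. This path comes back to the route at 8.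

Step 2. Closure of the phenoxide on the unsubstituted terminus of the π-allyl complex would erode the regiochemistry towards the isopropylidene isomer. Palladium-mediated re-ionisation of the tertiary allylic aryl ether would have the same effect. Slow oxidative addition at C–Br would start a second annulation. The fallback builds the five-membered ring by acylation and installs the methylene by olefination. It sets out from 1. Friedel–Crafts acylation with 2-bromo-2-methylpropanoyl bromide and AlCl3 should give 2-bromo-1-(5-bromo-2,4-dihydroxyphenyl)-2-methylpropan-1-one F2. K2CO3 in acetone closes it to 5-bromo-6-hydroxy-2,2-dimethyl-1-benzofuran-3(2H)-one F3. MOMCl and i-Pr2NEt give 5-bromo-6-(methoxymethoxy)-2,2-dimethyl-1-benzofuran-3(2H)-one F4, and Wittig methylenation with methylenetriphenylphosphorane comes back to the route at 5.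

Step 9. Three processes may consume the partners: protodeboronation of the electron-rich ortho-alkoxy boronate, opening of the pyranone by aqueous carbonate, and palladium(0) ionisation of the allyl aryl ether. The fallback is a base-free Negishi coupling at room temperature. It sets out from 11. Bromine–lithium exchange with n-BuLi in THF at −78 °C gives [7-(methoxymethoxy)-2,2-dimethyl-2H-chromen-6-yl]lithium F5. ZnCl2 converts it into chloro[7-(methoxymethoxy)-2,2-dimethyl-2H-chromen-6-yl]zinc F6. Coupling with 16 under Pd2(dba)3/SPhos in THF comes back to the route at 18.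

Further compounds
F1 | step 4 | 5-bromo-3-(bromomethyl)-6-(methoxymethoxy)-2,2-dimethyl-2,3-dihydro-1-benzofuran-3-ol (racemic) | COCOc1cc2OC(C)(C)C(O)(CBr)c2cc1Br
F2 | step 2 | 2-bromo-1-(5-bromo-2,4-dihydroxyphenyl)-2-methylpropan-1-one | CC(C)(Br)C(=O)c1cc(Br)c(O)cc1O
F3 | step 2 | 5-bromo-6-hydroxy-2,2-dimethyl-1-benzofuran-3(2H)-one | CC1(C)Oc2cc(O)c(Br)cc2C1=O
F4 | step 2 | 5-bromo-6-(methoxymethoxy)-2,2-dimethyl-1-benzofuran-3(2H)-one | CC1(C)Oc2cc(OCOC)c(Br)cc2C1=O
F5 | step 9 | [7-(methoxymethoxy)-2,2-dimethyl-2H-chromen-6-yl]lithium | COCOc1cc2OC(C)(C)C=Cc2cc1[Li]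
F6 | step 9 | chloro[7-(methoxymethoxy)-2,2-dimethyl-2H-chromen-6-yl]zinc | COCOc1cc2OC(C)(C)C=Cc2cc1[Zn]Cl
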